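**Assumption:** the four starting materials are taken as catalogue chemicals ((R)-styrene oxide in ≥98% ee); locants C2–C8a are those of the chromene-4,7-dione skeleton of the target, whose single stereocentre (C2) is S.

## Retrosynthetic overview

1. Ring C is closed last: the C2 hydroxyl displaces the C8a methoxy group of a dearomatised ring A (addition–elimination, C2–O bond untouched), triggered by unmasking the C4 ketone.
2. The C8 quaternary centre comes from dearomative gem-diprenylation of a symmetric 4-substituted 3,5-dimethoxyphenol; ring A stays aromatic until then.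
3. Key C3–C4 bond: a 2-lithio-1,3-dithiane (acyl anion for C4) opens (R)-styrene oxide at its CH2 carbon; two normally electrophilic carbons are joined and the epoxide oxygen becomes O1.
4. The dithiane comes from 4-hydroxy-2,6-dimethoxybenzaldehyde.
5. Ring order: ring A and the phenyl ring are bought; ring A is dearomatised in step 3; ring C forms in step 4.

## Route

Step 1
Reactants: 1 4-hydroxy-2,6-dimethoxybenzaldehyde; 2 propane-1,3-dithiol
Product: 3 aryl dithiane 4-(1,3-dithian-2-yl)-3,5-dimethoxyphenol
Conditions: BF3·OEt2 (0.2 equiv), CH2Cl2, 0 °C to rt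
Reagents that add atoms: propane-1,3-dithiol (compound 2), SCCCS
Why: Lewis-acid-catalysed dithioacetalisation (Corey–Seebach dithiane formation) turns the aldehyde carbon into a C–H acidic masked acyl anion centre, while the phenol and aryl methyl ethers are inert.

Step 2
Reactants: 3 aryl dithiane 4-(1,3-dithian-2-yl)-3,5-dimethoxyphenol; 4 (R)-styrene oxide
Product: 6 carbinol 4-{2-[(2S)-2-hydroxy-2-phenylethyl]-1,3-dithian-2-yl}-3,5-dimethoxyphenol, via dilithio dianion 5 (not isolated)
Conditions: n-BuLi (2.2 equiv), THF, −30 to 0 °C; then 4 (1.2 equiv), −30 °C to rt; aq. NH4Cl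
Reagents that add atoms: (R)-styrene oxide (compound 4), C1O[C@@H]1c1ccccc1
Why: Corey–Seebach umpolung on the unprotected phenol, in which the 2-lithio-1,3-dithiane carbon of the O,C-dianion (acyl anion equivalent for C4) opens the epoxide by SN2 at the unsubstituted CH2 (C3), so the benzylic C–O bond is never broken and the (R)-epoxide gives the (S)-carbinol (the descriptor changes only through CIP ranking) with the future O1 already in place.

Step 3
Reactants: 6 carbinol 4-{2-[(2S)-2-hydroxy-2-phenylethyl]-1,3-dithian-2-yl}-3,5-dimethoxyphenol; 7 prenyl bromide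
Product: 9 dienone 4-{2-[(2S)-2-hydroxy-2-phenylethyl]-1,3-dithian-2-yl}-3,5-dimethoxy-6,6-bis(3-methylbut-2-en-1-yl)cyclohexa-2,4-dien-1-one, via monoprenyl phenol 8 (not isolated)
Conditions: NaH (2.1 equiv, two portions), 7 (2.3 equiv), toluene, 0 °C to rt
Reagents that add atoms: prenyl bromide (compound 7), CC(C)=CCBr
Why: Alkylative dearomatisation by ortho-C-alkylation of a tight-ion-pair sodium phenoxide in a non-polar solvent (para position blocked), in which the first prenylation gives phenol 8 and the second enters the same, now more electron-rich carbon because the resulting 3,5-dimethoxy-2,4-dienone is a doubly vinylogous ester; only the phenol is deprotonated, so the secondary alcohol, the dithiane and the remote stereocentre are untouched, and the product is expected to need separation from the 2,6-diprenyl isomer.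

Step 4
Reactants: 9 dienone 4-{2-[(2S)-2-hydroxy-2-phenylethyl]-1,3-dithian-2-yl}-3,5-dimethoxy-6,6-bis(3-methylbut-2-en-1-yl)cyclohexa-2,4-dien-1-one
Product: 11 Griffinone A, via hydroxy ketone 10 (not isolated)
Conditions: MeI (10 equiv), CaCO3 (5 equiv), MeCN–H2O (9:1), 45 °C; then PPTS (0.2 equiv), CH2Cl2, rt
Reagents that add atoms: water, O
Why: Alkylative dithiane hydrolysis (S-methylation, thionium ion, water) unmasks the C4 ketone without touching the prenyl alkenes, and under mild acid the (S)-hydroxyl adds to C8a, the vinylogous-ester carbon activated by both C4=O and C7=O, and expels methanol (intramolecular oxa-Michael addition–elimination closing the six-membered ring C), so the C2–O bond is never broken and S is retained.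

## Compound list

1 | 4-hydroxy-2,6-dimethoxybenzaldehyde | COc1cc(O)cc(OC)c1C=O | starting material
2 | propane-1,3-dithiol | SCCCS | starting material
3 | 4-(1,3-dithian-2-yl)-3,5-dimethoxyphenol | COc1cc(O)cc(OC)c1C1SCCCS1 | intermediate
4 | (R)-styrene oxide, (2R)-2-phenyloxirane | C1O[C@@H]1c1ccccc1 | starting material
5 | lithium 4-(2-lithio-1,3-dithian-2-yl)-3,5-dimethoxyphenolate (dilithio dianion, not isolated) | [Li+].[Li+].COc1cc([O-])cc(OC)c1[C-]1SCCCS1 | intermediate
6 | 4-{2-[(2S)-2-hydroxy-2-phenylethyl]-1,3-dithian-2-yl}-3,5-dimethoxyphenol | COc1cc(O)cc(OC)c1C1(C[C@H](O)c2ccccc2)SCCCS1 | intermediate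
7 | prenyl bromide, 1-bromo-3-methylbut-2-ene | CC(C)=CCBr | starting material
8 | 4-{2-[(2S)-2-hydroxy-2-phenylethyl]-1,3-dithian-2-yl}-3,5-dimethoxy-2-(3-methylbut-2-en-1-yl)phenol (not isolated) | COc1cc(O)c(CC=C(C)C)c(OC)c1C1(C[C@H](O)c2ccccc2)SCCCS1 | intermediate
9 | 4-{2-[(2S)-2-hydroxy-2-phenylethyl]-1,3-dithian-2-yl}-3,5-dimethoxy-6,6-bis(3-methylbut-2-en-1-yl)cyclohexa-2,4-dien-1-one | COC1=CC(=O)C(CC=C(C)C)(CC=C(C)C)C(OC)=C1C1(C[C@H](O)c2ccccc2)SCCCS1 | intermediate
10 | 4-[(3S)-3-hydroxy-3-phenylpropanoyl]-3,5-dimethoxy-6,6-bis(3-methylbut-2-en-1-yl)cyclohexa-2,4-dien-1-one (not isolated) | COC1=CC(=O)C(CC=C(C)C)(CC=C(C)C)C(OC)=C1C(=O)C[C@H](O)c1ccccc1 | intermediate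
11 | Griffinone A, (2S)-5-methoxy-8,8-bis(3-methylbut-2-en-1-yl)-2-phenyl-2,3-dihydro-4H-chromene-4,7(8H)-dione | COC1=CC(=O)C(CC=C(C)C)(CC=C(C)C)C2=C1C(=O)C[C@@H](c1ccccc1)O2 | target

## Step count and risks

Total step count: 4. Longest linear sequence: 4 steps (1 → 3 → 6 → 9 → 11).

**Step 3 (most likely to fail).** The second prenyl group may enter the free ortho carbon instead, giving the 2,6-diprenylphenol and then a triprenyl dienone, or O-alkylation may compete. The fallback sets out from 6 and comes back to the route at 11. It replaces SN2 alkylation by titanium phenoxide/π-allylpalladium chemistry and makes the prenyl groups afterwards by olefin metathesis. Compound 6 with allyl alcohol, Pd(OAc)2, PPh3 and Ti(OiPr)4 in toluene at 50 °C gives, through the monoallyl phenol F4, the gem-diallyl dienone F5; this type of electrophile is known to attack an alkyl-bearing ortho carbon of 3,5-dimethoxyphenols with dearomatisation. MeI/CaCO3 followed by PPTS, as in step 4, then gives, through the diallyl hydroxy ketone F6, the 8,8-diallyl analogue F7. Double cross-metathesis of F7 with 2-methylbut-2-ene (second-generation Grubbs catalyst RuCl2(=CHPh)(H2IMes)(PCy3), CH2Cl2, 40 °C) gives 11. The metathesis is placed after dithiane removal because thioacetals poison the ruthenium catalyst.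

**Step 4.** The hindered dithiane may hydrolyse slowly, hydroxy ketone 10 may dehydrate to the enone under acid, or the hydroxyl may close onto C5 instead of C8a. The fallback sets out from 9 and comes back to the route at 11. It closes ring C before unmasking, under reversible base conditions where no C4 carbonyl is present, so neither β-elimination nor retro-oxa-Michael racemisation can occur. Compound 9 with KOtBu (0.2 equiv) in THF at rt forms the alkoxide, which adds to C8a and expels methoxide; because the exchange is reversible, the less congested isomer (small methoxy group next to C6–H) should accumulate, giving the spiro-dithiane F8. MeI/CaCO3 hydrolysis of F8 then gives 11.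

**Step 2.** The para-phenoxide lowers the acidity of the dithiane C–H and the two ortho methoxy groups hinder the carbanion, so dianion formation or epoxide opening may stall. The fallback sets out from 3 and comes back to the route at 6. It uses a protected monoanion in place of the dianion. TIPSCl and imidazole in DMF convert 3 into the silyl ether F1; n-BuLi (1.1 equiv) in THF at −30 °C gives the soluble 2-lithio dithiane F2, which opens 4 at the CH2 carbon to give the silyl ether carbinol F3; Bu4NF in THF returns 6.

Further compounds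

F1 | step 2 | triisopropyl[4-(1,3-dithian-2-yl)-3,5-dimethoxyphenoxy]silane | COc1cc(O[Si](C(C)C)(C(C)C)C(C)C)cc(OC)c1C1SCCCS1
F2 | step 2 | 2-lithio derivative of F1 (formed in the flask) | [Li+].COc1cc(O[Si](C(C)C)(C(C)C)C(C)C)cc(OC)c1[C-]1SCCCS1
F3 | step 2 | (1S)-2-{2-[2,6-dimethoxy-4-(triisopropylsilyloxy)phenyl]-1,3-dithian-2-yl}-1-phenylethanol | COc1cc(O[Si](C(C)C)(C(C)C)C(C)C)cc(OC)c1C1(C[C@H](O)c2ccccc2)SCCCS1
F4 | step 3 | 2-allyl-4-{2-[(2S)-2-hydroxy-2-phenylethyl]-1,3-dithian-2-yl}-3,5-dimethoxyphenol (formed in the flask) | COc1cc(O)c(CC=C)c(OC)c1C1(C[C@H](O)c2ccccc2)SCCCS1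
F5 | step 3 | 6,6-diallyl-4-{2-[(2S)-2-hydroxy-2-phenylethyl]-1,3-dithian-2-yl}-3,5-dimethoxycyclohexa-2,4-dien-1-one | COC1=CC(=O)C(CC=C)(CC=C)C(OC)=C1C1(C[C@H](O)c2ccccc2)SCCCS1
F6 | step 3 | 6,6-diallyl-4-[(3S)-3-hydroxy-3-phenylpropanoyl]-3,5-dimethoxycyclohexa-2,4-dien-1-one (formed in the flask) | COC1=CC(=O)C(CC=C)(CC=C)C(OC)=C1C(=O)C[C@H](O)c1ccccc1
F7 | step 3 | (2S)-8,8-diallyl-5-methoxy-2-phenyl-2,3-dihydro-4H-chromene-4,7(8H)-dione | COC1=CC(=O)C(CC=C)(CC=C)C2=C1C(=O)C[C@@H](c1ccccc1)O2
F8 | step 4 | (2S)-5-methoxy-8,8-bis(3-methylbut-2-en-1-yl)-2-phenyl-2,3-dihydrospiro[chromene-4,2'-[1,3]dithian]-7(8H)-one | COC1=CC(=O)C(CC=C(C)C)(CC=C(C)C)C2=C1C1(SCCCS1)C[C@@H](c1ccccc1)O2
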